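**Retrosynthetic overview**
1. Target 10 ⇐ tris-MOM aryl ketone 9, by acid-catalysed acetal cleavage in the last step.
2. 9 ⇐ aryllithium 8 (from phloroglucinol 6 via 7) + hydroxy morpholine amide 5; this is the only C–C bond made, since all 20 chain carbons and the four Z-alkenes come intact from EPA 1.
3. 5 ⇐ cis-epoxy amide 4, by catalyst-controlled reductive opening that cleaves C18–O and keeps C17–O (the proposed new step).
4. 4 ⇐ EPA 1, by enzymatic 17,18-epoxidation; this C–O bond formation is the key step and fixes the C17 configuration.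
5. Rings: no ring of the target is built (the benzene ring arrives with 6); the only ring made is the transient oxirane (step 1), opened in step 3.

Assumption: wild-type P450 BM3 gives the 17S,18R epoxide of EPA (as recalled, about 95% ee), and the antipode of (η5-C5H4-menthyl)2TiCl2 that cleaves the C–O bond at the R-configured carbon of a cis-dialkyl epoxide is the one used; one pilot run with each antipode on 4 settles which it is.

**Step 1**
Reactants: 1 (5Z,8Z,11Z,14Z,17Z)-icosa-5,8,11,14,17-pentaenoic acid (EPA)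
Product: 2 (5Z,8Z,11Z,14Z)-16-[(2S,3R)-3-ethyloxiran-2-yl]hexadeca-5,8,11,14-tetraenoic acid
Conditions: P450 BM3 (CYP102A1, wild type, E. coli lysate), NADP+ (cat.), glucose dehydrogenase, D-glucose, catalase, air, K2HPO4/KH2PO4 buffer pH 7.8, 25 °C
Reagents that add atoms: dioxygen, O=O
Why: Enzymatic alkene epoxidation (cytochrome P450 monooxygenase); the substrate channel anchors the carboxylate and presents only the last double bond to the iron-oxo oxidant, a known outcome for EPA that forms the C17–O bond with S configuration at C17 (the cis geometry makes C18 R).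

**Step 2**
Reactants: 2 (5Z,8Z,11Z,14Z)-16-[(2S,3R)-3-ethyloxiran-2-yl]hexadeca-5,8,11,14-tetraenoic acid
Product: 4 (5Z,8Z,11Z,14Z)-16-[(2S,3R)-3-ethyloxiran-2-yl]-1-(morpholin-4-yl)hexadeca-5,8,11,14-tetraen-1-one, via acyl imidazolide 3 (not isolated)
Conditions: CDI (1.1 equiv), CH2Cl2, 0 °C → rt, 1 h; then morpholine (1.5 equiv), rt
Reagents that add atoms: morpholine, C1COCCN1
Why: Amide coupling through the acyl imidazolide (CDI activation) runs under neutral conditions that leave the cis-epoxide and skipped tetraene untouched, and the morpholine amide is a ketone-stop acyl donor with no N–O bond for trivalent titanium to cleave.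

**Step 3**
Reactants: 4 (5Z,8Z,11Z,14Z)-16-[(2S,3R)-3-ethyloxiran-2-yl]-1-(morpholin-4-yl)hexadeca-5,8,11,14-tetraen-1-one
Product: 5 (5Z,8Z,11Z,14Z,17R)-17-hydroxy-1-(morpholin-4-yl)icosa-5,8,11,14-tetraen-1-one
Conditions: (η5-C5H4-menthyl)2TiCl2 (Kagan's complex, 10 mol %, the enantiomer that opens 4 at C18 to give the 17R alcohol), Zn dust (2 equiv), 2,4,6-collidine·HCl (2.5 equiv), 1,4-cyclohexadiene (20 equiv), THF, 25 °C
Reagents that add atoms: none
Why: Proposed new method: catalyst-controlled regiodivergent reductive opening of an enantiopure, unfunctionalised cis-dialkyl (pseudo-meso) epoxide inside a skipped polyene; the trivalent titanocene (η5-C5H4-menthyl)2TiCl made in situ binds the oxirane oxygen and, because the two C–O bonds of a cis-epoxide are mirror-related, its chiral menthyl pocket should break only the bond at the R-configured carbon (C18); the resulting secondary C18 radical has only 4-exo or 5-endo cyclisation paths and is quenched by the large excess of 1,4-cyclohexadiene before it can abstract a bis-allylic hydrogen, after which collidinium chloride protonates the Ti–O bond and Zn returns titanium to the trivalent state; the C17–O bond from step 1 is never touched, so C17 becomes the R carbinol with retention, and the minor 17R,18S epoxide is diverted to the separable 18-hydroxy regioisomer, which raises the ee of 5; closest known reaction type: titanocene-catalysed enantioselective radical opening of meso-epoxides and regiodivergent opening of ether-substituted cis-epoxides.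

**Step 4**
Reactants: 6 benzene-1,3,5-triol (phloroglucinol)
Product: 7 1,3,5-tris(methoxymethoxy)benzene
Conditions: NaH (3.6 equiv), MOMCl (3.6 equiv), DMF, 0 °C → rt
Reagents that add atoms: chloromethyl methyl ether (MOMCl), COCCl
Why: Williamson-type O-alkylation of the phenoxides gives the tris-acetal, which protects the phenols against organolithiums and directs the later ortho-lithiation.

**Step 5**
Reactants: 5 (5Z,8Z,11Z,14Z,17R)-17-hydroxy-1-(morpholin-4-yl)icosa-5,8,11,14-tetraen-1-one; 7 1,3,5-tris(methoxymethoxy)benzene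
Product: 9 (5Z,8Z,11Z,14Z,17R)-17-hydroxy-1-[2,4,6-tris(methoxymethoxy)phenyl]icosa-5,8,11,14-tetraen-1-one, via aryllithium 8 (not isolated)
Conditions: 7 (2.6 equiv), n-BuLi (2.5 equiv), THF, 0 °C, 1 h; then 5 (1 equiv), −78 → −20 °C; sat. NH4Cl
Reagents that add atoms: none
Why: Directed ortho-lithiation between two OMOM groups, then nucleophilic acyl substitution on the morpholine amide (Weinreb-type ketone synthesis); the chelated tetrahedral adduct stops at the ketone, the first equivalent of 8 masks the C17 alcohol as its lithium alkoxide, and at −78 °C the hindered aryllithium does not deprotonate the bis-allylic positions.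

**Step 6**
Reactants: 9 (5Z,8Z,11Z,14Z,17R)-17-hydroxy-1-[2,4,6-tris(methoxymethoxy)phenyl]icosa-5,8,11,14-tetraen-1-one
Product: 10 (5Z,8Z,11Z,14Z,17R)-17-hydroxy-1-(2,4,6-trihydroxyphenyl)icosa-5,8,11,14-tetraen-1-one
Conditions: HCl (1.25 M in MeOH), THF, 35 °C, Ar, dark
Reagents that add atoms: none
Why: Acid-catalysed transacetalisation (MOM ether cleavage) in methanol traps the methoxymethyl cation as dimethoxymethane, under acid mild enough for the skipped Z-tetraene and the homoallylic alcohol, so C17 is not touched.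

**Compound list**
1 | (5Z,8Z,11Z,14Z,17Z)-icosa-5,8,11,14,17-pentaenoic acid (EPA) | CC/C=C\C/C=C\C/C=C\C/C=C\C/C=C\CCCC(=O)O | starting material
2 | (5Z,8Z,11Z,14Z)-16-[(2S,3R)-3-ethyloxiran-2-yl]hexadeca-5,8,11,14-tetraenoic acid | CC[C@H]1O[C@H]1C/C=C\C/C=C\C/C=C\C/C=C\CCCC(=O)O | intermediate
3 | (5Z,8Z,11Z,14Z)-16-[(2S,3R)-3-ethyloxiran-2-yl]-1-(1H-imidazol-1-yl)hexadeca-5,8,11,14-tetraen-1-one (acyl imidazolide) | CC[C@H]1O[C@H]1C/C=C\C/C=C\C/C=C\C/C=C\CCCC(=O)n1ccnc1 | intermediate
4 | (5Z,8Z,11Z,14Z)-16-[(2S,3R)-3-ethyloxiran-2-yl]-1-(morpholin-4-yl)hexadeca-5,8,11,14-tetraen-1-one | CC[C@H]1O[C@H]1C/C=C\C/C=C\C/C=C\C/C=C\CCCC(=O)N1CCOCC1 | intermediate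
5 | (5Z,8Z,11Z,14Z,17R)-17-hydroxy-1-(morpholin-4-yl)icosa-5,8,11,14-tetraen-1-one | CCC[C@@H](O)C/C=C\C/C=C\C/C=C\C/C=C\CCCC(=O)N1CCOCC1 | intermediate
6 | benzene-1,3,5-triol (phloroglucinol) | Oc1cc(O)cc(O)c1 | starting material
7 | 1,3,5-tris(methoxymethoxy)benzene | COCOc1cc(OCOC)cc(OCOC)c1 | intermediate
8 | [2,4,6-tris(methoxymethoxy)phenyl]lithium | [Li]c1c(OCOC)cc(OCOC)cc1OCOC | intermediate
9 | (5Z,8Z,11Z,14Z,17R)-17-hydroxy-1-[2,4,6-tris(methoxymethoxy)phenyl]icosa-5,8,11,14-tetraen-1-one | CCC[C@@H](O)C/C=C\C/C=C\C/C=C\C/C=C\CCCC(=O)c1c(OCOC)cc(OCOC)cc1OCOC | intermediate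
10 | (5Z,8Z,11Z,14Z,17R)-17-hydroxy-1-(2,4,6-trihydroxyphenyl)icosa-5,8,11,14-tetraen-1-one | CCC[C@@H](O)C/C=C\C/C=C\C/C=C\C/C=C\CCCC(=O)c1c(O)cc(O)cc1O | target

**Totals and risks**
Total step count: 6. Longest linear sequence: 5 (steps 1, 2, 3, 5, 6).

Most likely to fail, step 3 (the proposed new step). The chiral titanocene may not discriminate ethyl from Z-allyl well enough, or radical chemistry may scramble the skipped tetraene. The fallback uses known chemistry, sets out from 4 and comes back at 5. Periodic acid (H5IO6, THF/H2O, 0 °C) cleaves the epoxide of 4 to the aldehyde (3Z,6Z,9Z,12Z)-17-(morpholin-4-yl)-17-oxoheptadeca-3,6,9,12-tetraenal F1, which is used crude. Brown allylboration with (+)-Ipc2B(allyl), made from (+)-Ipc2BOMe and allylMgBr (the α-pinene antipode that attacks the Re face), in Et2O at −78 °C sets C17 and gives (5Z,8Z,11Z,14Z,17R)-17-hydroxy-1-(morpholin-4-yl)icosa-5,8,11,14,19-pentaen-1-one F2. Selective hydrogenation of the terminal vinyl group over the Z-disubstituted alkenes with RhCl(PPh3)3 and H2 (1 atm, benzene/EtOH, stopped at one equivalent) then gives 5.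

Second, step 5. The hindered aryllithium may enolise the amide or add sluggishly. The fallback sets out from 5 and comes back at 9. LiAlH4 (THF, −20 °C, inverse addition) reduces the morpholine amide to the aldehyde (5Z,8Z,11Z,14Z,17R)-17-hydroxyicosa-5,8,11,14-tetraenal F3. Addition of 8 at −78 °C, which is fast and reliable for aldehydes, gives the C1-epimeric (5Z,8Z,11Z,14Z,17R)-1-[2,4,6-tris(methoxymethoxy)phenyl]icosa-5,8,11,14-tetraene-1,17-diol F4. Activated MnO2 in CH2Cl2 oxidises only the benzylic carbinol and gives 9.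

Third, step 6. Acid may cause C-alkylation of the free phloroglucinol by formaldehyde equivalents or damage the polyene. The fallback replaces acid-labile by fluoride-labile protection, sets out from 6 and comes back at 10. NaH and SEMCl in DMF give 1,3,5-tris{[2-(trimethylsilyl)ethoxy]methoxy}benzene F5. n-BuLi in THF at 0 °C gives (2,4,6-tris{[2-(trimethylsilyl)ethoxy]methoxy}phenyl)lithium F6, which with 5 at −78 °C gives (5Z,8Z,11Z,14Z,17R)-17-hydroxy-1-(2,4,6-tris{[2-(trimethylsilyl)ethoxy]methoxy}phenyl)icosa-5,8,11,14-tetraen-1-one F7. TBAF in THF at 50 °C under argon removes the three SEM groups and gives 10.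

**Further compounds**
F1 | step 3 | (3Z,6Z,9Z,12Z)-17-(morpholin-4-yl)-17-oxoheptadeca-3,6,9,12-tetraenal | O=CC/C=C\C/C=C\C/C=C\C/C=C\CCCC(=O)N1CCOCC1
F2 | step 3 | (5Z,8Z,11Z,14Z,17R)-17-hydroxy-1-(morpholin-4-yl)icosa-5,8,11,14,19-pentaen-1-one | C=CC[C@@H](O)C/C=C\C/C=C\C/C=C\C/C=C\CCCC(=O)N1CCOCC1
F3 | step 5 | (5Z,8Z,11Z,14Z,17R)-17-hydroxyicosa-5,8,11,14-tetraenal | CCC[C@@H](O)C/C=C\C/C=C\C/C=C\C/C=C\CCCC=O
F4 | step 5 | (5Z,8Z,11Z,14Z,17R)-1-[2,4,6-tris(methoxymethoxy)phenyl]icosa-5,8,11,14-tetraene-1,17-diol (C1 epimers) | CCC[C@@H](O)C/C=C\C/C=C\C/C=C\C/C=C\CCCC(O)c1c(OCOC)cc(OCOC)cc1OCOC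
F5 | step 6 | 1,3,5-tris{[2-(trimethylsilyl)ethoxy]methoxy}benzene | C[Si](C)(C)CCOCOc1cc(OCOCC[Si](C)(C)C)cc(OCOCC[Si](C)(C)C)c1
F6 | step 6 | (2,4,6-tris{[2-(trimethylsilyl)ethoxy]methoxy}phenyl)lithium | [Li]c1c(OCOCC[Si](C)(C)C)cc(OCOCC[Si](C)(C)C)cc1OCOCC[Si](C)(C)C
F7 | step 6 | (5Z,8Z,11Z,14Z,17R)-17-hydroxy-1-(2,4,6-tris{[2-(trimethylsilyl)ethoxy]methoxy}phenyl)icosa-5,8,11,14-tetraen-1-one | CCC[C@@H](O)C/C=C\C/C=C\C/C=C\C/C=C\CCCC(=O)c1c(OCOCC[Si](C)(C)C)cc(OCOCC[Si](C)(C)C)cc1OCOCC[Si](C)(C)C
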